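## Analysis of the target

The target (C56H42O12) is a linear resveratrol tetramer made of three 2,3-diaryl-2,3-dihydrobenzofurans. Ring A, a resorcinol ring, is the benzo ring of dihydrobenzofuran 1 (O1, C2, C3); it carries the E-4-hydroxystyryl group at C4, C3 bears a 3,5-dihydroxyphenyl group and C2 bears ring B. Ring B is a phenol ring and the benzo ring of dihydrobenzofuran 2 (C2′ with 4-hydroxyphenyl, C3′ with ring C). Ring C is a second resorcinol ring and the benzo ring of dihydrobenzofuran 3 (C2″ with 4-hydroxyphenyl, C3″ with 3,5-dihydroxyphenyl). All six stereocentres are R and each dihydrofuran is 2,3-trans; the three pairs are separated by flat arenes, so each pair needs its own control element. Sensitive features are the nine phenols, the electron-rich stilbene, and three benzylic C2–O bonds that ionise under acid because each C2 aryl carries a para oxygen. The stilbene next to C3 on ring A can also trap such cations. The hard part is the substitution of rings A and C: oxygen, a carbon and a second carbon on three neighbouring positions, the second carbon lying meta to both ring oxygens, where electrophilic substitution does not go. The strategy rests on this triad, C7a (oxygen), C3a (bearing C3) and C4 (bearing the styryl carbon) in ring A and its counterpart in ring C. It maps onto a 3-alkoxyaryne, whose two aryne carbons become C3a and C4.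

## Retrosynthetic reasoning

Dihydrobenzofuran 1 is numbered O1/C2/C3 on ring A, dihydrobenzofuran 2 C2′/C3′ on ring B, dihydrobenzofuran 3 C2″/C3″ on ring C.

47 to 46. The nine O–methyl bonds are cut last. Methyl ethers survive fluoride, organolithiums, hydride, carbenes and palladium, and 46 carries no other protecting group, so one Lewis-acid step finishes the synthesis.

46 to 45 and 44. The C2′–O bond of the central ring is cut. C2′ carries a 4-methoxyphenyl group, so the alcohol 45 ionises under mild acid and the ring B phenol closes the five-membered ring anti to ring C. This sets C2′ from C3′ and makes the carbinol configuration of 44 irrelevant. The ring B phenol is kept as its methoxymethyl ether (44) until this point, so the same acid unmasks it.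

44 to 43. The C2′–H bond is cut back to a ketone. In 43 the carbon that becomes C3′ is doubly benzylic and α to the carbonyl, hence freely epimerisable. A chiral hydrogenation catalyst can therefore select one α-epimer while reducing the ketone, and this is the only place where C3′ can be set independently of the four remote stereocentres.

43 to 30 and 42. The C3′–ring B bond is cut as a ketone α-arylation. It joins two halves of similar size, uses the aryl ketone that the key step leaves on the eastern half (42) and the bromine that ring B brings along (30), and needs no further activation of either partner.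

30 to 28, and 42 to 41. In the western half the aryl benzyl ketone 28 is the precursor of the stilbene (reduction to 29, neutral dehydration). In both halves the trans ring is reached from the cis ring (25, 41) by acid, which inverts C2 through reversible C2–O ionisation and leaves C3 alone. This is done at the ketone stage because a ketone side chain cannot ionise and no stilbene is present yet.

23 to 22 and 21, and 39 to 38 and 37. The C2–C3 bond of dihydrobenzofurans 1 and 3 is cut as a carbene C–H insertion. The diaryl ketone left by the key step becomes the carbene carbon (C3) through hydrazone and diazo compound, and the benzylic CH2 of the aryl benzyl ether becomes C2. A chiral dirhodium catalyst fixes C3 absolutely. The second ketone must be out of the way, so it is reduced and silylated first (18 to 20, 34 to 36).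

18 to 16 and 15 through 17, and 34 to 32 and 15 through 33. This is the key disconnection. Two bonds on ring A are cut at once, ring A–CH2 and ring A–C(=O), leading to the aryne 17 and the 1,3-diketone 15. The cut is made here because no other operation places a carbon substituent meta to both oxygens and a second one beside it in a single step. It also delivers both carbons as ketones, each of which is used later. The forward reaction has to control which aryne carbon takes the enolate and which carbonyl is transferred.

16 and 32 to 9. Both aryne precursors come from one phenol, 9, by etherification with 12 or 31. 9 goes back through 5 and 4 to 1, the bromine between the oxygens being the handle that carries silicon onto carbon. 12 comes from 10, and 15 from 13 and 14.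

## Alternatives that were turned down

Alternative 1: The C2′–C3′ bond of the central dihydrofuran is traced back to a six-membered 1,3-benzoxazine A2 with an N–H between the two benzylic carbons. In the forward key step an anomeric amide aminates the nitrogen, the resulting 1,1-diazene loses N2, and the two benzylic radicals recombine to the nona-O-methyl ether A1 (identical with 46).
- For it: A2 could be assembled by a metal-free condensation that also joins the halves, and the step needs no diazo compound and no acid in the presence of the stilbene. On the economy of the union it is stronger than the route chosen here.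
- Against it: the nitrogen of A2 is part of a hindered N,O-acetal and is a poor nucleophile. The diarylmethyl radical at C3′ is planar and long-lived, so the configuration at C3′ relative to the four remote centres would be lost exactly where control is most needed. The route also says nothing about the crowded patterns of rings A and C.
- Comparison: the chosen strategy solves those patterns and fixes C3′ with a chiral catalyst before the ring closes.

Alternative 2: Ring C is built rather than bought. Three of its C–C bonds are cut to give the 1,6-diyne A4 (ynol ether oxygen, C2″ and C3″ in the tether) and ethoxyacetylene A5. A metal-catalysed [2+2+2] cyclotrimerisation would give A3, closing ring C and dihydrofuran 3 together.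
- For it: both stereocentres are set trans in an open chain before any ring exists, so no cis isomer has to be corrected. On this point it is stronger than the chosen route.
- Against it: a secondary benzylic ynol ether is fragile, and the tether does not fix the orientation of A5, which decides between the 6-ethoxy and 5-ethoxy arene. A3 carries only a silyloxymethyl group that must be homologated before any union, and ring A would need a second, different cyclotrimerisation.
- Comparison: the chosen strategy starts from a commercial arene, installs both carbon substituents at the oxidation level that is used afterwards, and serves both halves with one reaction.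

Alternative 3: The C3′–ring B and C2′–aryl bonds are cut together. The eastern alkenyl boronate A7 and 4-methoxyphenyllithium A8 form an ate complex. Palladium, after oxidative addition to the western aryl triflate A9, induces a 1,2-shift of the aryl group from boron to C2′ while ring B is delivered to C3′, giving the boronate A6. Oxidation of the C–B bond and C–O closure onto the aryl chloride would follow.
- For it: it is the most convergent union, and a chiral ligand sets C2′ and C3′ in one stereospecific event. This is clearly stronger than the dynamic kinetic resolution used here for C3′.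
- Against it: β-aryl alkenyl boronates are much poorer substrates than vinyl boronates, and direct Suzuki coupling of the migrating group competes. Ring C carries dihydrofuran 3 next to the reacting alkene. The later etherification of a secondary benzylic alcohol onto an aryl chloride is prone to β-hydride elimination. A7 and A9 still presuppose a way to make the two halves.
- Comparison: the chosen strategy offers that way, and its union consumes a ketone already in place.

Key step: step 9

Remarks on the chemistry (assumptions):
- The target SMILES encodes R at all six stereocentres with each dihydrofuran 2,3-trans; the route aims at this enantiomer.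
- The Rh2(PTAD)4 enantiomer that gives the (3R)-cis rings in steps 13 and 25 is chosen by trial.
- Which enantiomer of RuCl2(xylbinap)(daipen) selects the (R)-C3′ epimer in step 30 is to be established on the first run.
- The carbinol centres of 19–24, 29 and 35–40 are uncontrolled, the α-centre of 43 is a mixture, and the carbinol centre of 44 and 45 is erased in step 31; these centres are drawn without descriptor.

Step 1
Reactants: 1 5-methoxyresorcinol
Product: 2 1-methoxy-3,5-bis(methoxymethoxy)benzene
Conditions: MOMCl, i-Pr2NEt, CH2Cl2, 0 °C to rt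
Reagents that add atoms: chloromethyl methyl ether, COCCl
Why: Double O-alkylation of the phenols (Williamson-type acetal ether formation); the methoxymethyl ethers are chosen as the strongest oxygen directing groups for the next step.

Step 2
Reactants: 2 1-methoxy-3,5-bis(methoxymethoxy)benzene
Product: 4 2-bromo-5-methoxy-1,3-bis(methoxymethoxy)benzene, via aryllithium 3 (not isolated)
Conditions: n-BuLi, THF, 0 °C; BrCCl2CCl2Br, −78 °C to rt
Reagents that add atoms: 1,2-dibromo-1,1,2,2-tetrachloroethane, BrC(Cl)(Cl)C(Cl)(Cl)Br
Why: Directed ortho-metalation; the hydrogen between the two chelating acetal ethers should be removed in preference to those beside the methyl ether, and the aryllithium is brominated by halogen transfer.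

Step 3
Reactants: 4 2-bromo-5-methoxy-1,3-bis(methoxymethoxy)benzene
Product: 5 2-bromo-5-methoxybenzene-1,3-diol
Conditions: HCl (3 M), MeOH, 40 °C
Reagents that add atoms: none
Why: Acid-catalysed acetal exchange with methanol frees both phenols; aryl bromide and methyl ether are inert.

Step 4
Reactants: 5 2-bromo-5-methoxybenzene-1,3-diol
Product: 9 3-hydroxy-5-methoxy-2-(trimethylsilyl)phenyl trifluoromethanesulfonate, via bis-silyl ether 6 (not isolated), via lithium phenoxide 7 (not isolated), via silyloxy triflate 8 (not isolated)
Conditions: (Me3Si)2NH, THF, 65 °C, evaporation; n-BuLi, THF, −78 °C to rt; Tf2O, −78 °C; 1 M HCl, THF, 0 °C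
Reagents that add atoms: hexamethyldisilazane, C[Si](C)(C)N[Si](C)(C)C; trifluoromethanesulfonic anhydride, O=S(=O)(OS(=O)(=O)C(F)(F)F)C(F)(F)F
Why: O-silylation, bromine–lithium exchange and anionic 1,3 O-to-C silyl migration (retro-Brook rearrangement) put silicon on carbon and leave a phenoxide that is triflated; 6 is symmetric, so either silyl group may migrate. The remaining aryl silyl ether hydrolyses far faster than the C–Si bond.

Step 5
Reactants: 10 3-bromo-4-hydroxybenzaldehyde
Product: 11 3-bromo-4-(methoxymethoxy)benzaldehyde
Conditions: MOMCl, i-Pr2NEt, CH2Cl2, 0 °C to rt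
Reagents that add atoms: chloromethyl methyl ether, COCCl
Why: Phenol protection as an acetal ether that withstands fluoride, hydride, hydrazine and alkoxide and is removable by mild acid.

Step 6
Reactants: 11 3-bromo-4-(methoxymethoxy)benzaldehyde
Product: 12 [3-bromo-4-(methoxymethoxy)phenyl]methanol
Conditions: NaBH4, MeOH, 0 °C
Reagents that add atoms: none
Why: Borohydride reduction of the aldehyde; aryl bromide and acetal are untouched.

Step 7
Reactants: 13 4′-methoxyacetophenone; 14 methyl 3,5-dimethoxybenzoate
Product: 15 1-(3,5-dimethoxyphenyl)-3-(4-methoxyphenyl)propane-1,3-dione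
Conditions: NaH, THF, reflux; aq. HCl
Reagents that add atoms: none
Why: Crossed Claisen condensation of the ketone enolate with a non-enolisable ester, driven by deprotonation of the 1,3-diketone.

Step 8
Reactants: 9 3-hydroxy-5-methoxy-2-(trimethylsilyl)phenyl trifluoromethanesulfonate; 12 [3-bromo-4-(methoxymethoxy)phenyl]methanol
Product: 16 3-{[3-bromo-4-(methoxymethoxy)phenyl]methoxy}-5-methoxy-2-(trimethylsilyl)phenyl trifluoromethanesulfonate
Conditions: PPh3, DIAD, THF, 0 °C to rt
Reagents that add atoms: none
Why: Mitsunobu etherification of the phenol with the primary benzylic alcohol; it avoids a free phenoxide, which under basic alkylation could attack the neighbouring silicon and set off the aryne too early.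

Step 9
Reactants: 16 3-{[3-bromo-4-(methoxymethoxy)phenyl]methoxy}-5-methoxy-2-(trimethylsilyl)phenyl trifluoromethanesulfonate; 15 1-(3,5-dimethoxyphenyl)-3-(4-methoxyphenyl)propane-1,3-dione
Product: 18 2-[3-{[3-bromo-4-(methoxymethoxy)phenyl]methoxy}-2-(3,5-dimethoxybenzoyl)-5-methoxyphenyl]-1-(4-methoxyphenyl)ethan-1-one, via aryne 17 (not isolated)
Conditions: CsF, MeCN, 80 °C
Reagents that add atoms: none
Why: Fluoride attacks silicon in 16 and triflate leaves, giving aryne 17, and the cesium enolate of 15 adds through its central carbon to the aryne carbon meta to the benzyloxy group. That carbon is chosen because the inductively withdrawing ether oxygen distorts the triple bond and stabilises the aryl anion that develops beside it. The aryl anion then adds to the nearer, more electrophilic 3,5-dimethoxybenzoyl carbonyl (the other is deactivated by para-methoxy donation), forming a benzocyclobutenoxide. Retro-aldol opening of this four-membered ring cleaves the old C–C bond of the diketone, so the aroyl group ends beside the oxygen and the CH2–C(=O)–aryl chain on the next carbon, which are the future C3 and stilbene carbon. The closest known reaction is the acyl-alkylation of arynes with β-ketoesters and 1,3-diketones. No ring persists and no stereocentre is formed. The step needs regioselectivity on the aryne, secured by the alkoxy group, and selectivity between the two carbonyls, which rests only on their electronic difference and would otherwise give a separable isomer with the aryl groups exchanged. An excess of 15 limits double arylation, and the new diaryl ketone has no α-hydrogen, so it cannot condense further.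

Step 10
Reactants: 18 2-[3-{[3-bromo-4-(methoxymethoxy)phenyl]methoxy}-2-(3,5-dimethoxybenzoyl)-5-methoxyphenyl]-1-(4-methoxyphenyl)ethan-1-one
Product: 19 [2-{[3-bromo-4-(methoxymethoxy)phenyl]methoxy}-6-[2-hydroxy-2-(4-methoxyphenyl)ethyl]-4-methoxyphenyl](3,5-dimethoxyphenyl)methanone (racemic carbinol)
Conditions: NaBH4, MeOH–THF, −20 to 0 °C
Reagents that add atoms: none
Why: Chemoselective borohydride reduction: the aryl benzyl ketone is open to hydride, the diaryl ketone sits between two ortho substituents. The two carbonyls must be told apart because hydrazine would close a 2,3-benzodiazepine on the 1,5-diketone.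

Step 11
Reactants: 19 hydroxy ketone from step 10
Product: 20 tert-butyldimethylsilyl ether of 19
Conditions: TBSCl, imidazole, DMF, rt
Reagents that add atoms: tert-butyldimethylsilyl chloride, CC(C)(C)[Si](C)(C)Cl
Why: Silylation masks the alcohol, which would otherwise undergo O–H insertion with the carbene; the bulky silyl ether also shields the neighbouring methine C–H.

Step 12
Reactants: 20 silyl ether ketone
Product: 21 hydrazone of 20 (C=N–NH2 at the diaryl ketone carbon)
Conditions: N2H4·H2O, AcOH (cat.), n-BuOH, 110 °C
Reagents that add atoms: hydrazine, NN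
Why: Condensation of hydrazine with the hindered diaryl ketone under forcing conditions gives the N-unsubstituted hydrazone; silyl ether, acetal and aryl bromide tolerate hydrazine.

Step 13
Reactants: 21 hydrazone
Product: 23 (2S,3R)-2-[3-bromo-4-(methoxymethoxy)phenyl]-4-[2-(tert-butyldimethylsilyloxy)-2-(4-methoxyphenyl)ethyl]-3-(3,5-dimethoxyphenyl)-6-methoxy-2,3-dihydrobenzofuran (2,3-cis), via diazo compound 22 (not isolated)
Conditions: MnO2, CH2Cl2, 0 °C, filtration; Rh2(PTAD)4 (1 mol %, enantiomer giving 3R), CH2Cl2, −20 °C to rt
Reagents that add atoms: none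
Why: MnO2 dehydrogenates the hydrazone to the diaryldiazomethane, and the dirhodium catalyst turns it into a donor/donor carbene that inserts 1,5 into the benzylic C–H bond of the aryl benzyl ether, closing the five-membered ring. Such insertions should give the 2,3-cis isomer, with C3 set as R by the chiral carboxylate ligands. The other 1,5 C–H bond, in the side chain, is a hindered methine.

Step 14
Reactants: 23 cis-dihydrobenzofuran silyl ether
Product: 24 1-(4-methoxyphenyl)-2-[(2S,3R)-2-[3-bromo-4-(methoxymethoxy)phenyl]-3-(3,5-dimethoxyphenyl)-6-methoxy-2,3-dihydrobenzofuran-4-yl]ethan-1-ol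
Conditions: TBAF, THF, rt
Reagents that add atoms: none
Why: Fluoride cleaves the Si–O bond; nothing else in the molecule is fluoride-labile.

Step 15
Reactants: 24 alcohol
Product: 25 1-(4-methoxyphenyl)-2-[(2S,3R)-2-[3-bromo-4-(methoxymethoxy)phenyl]-3-(3,5-dimethoxyphenyl)-6-methoxy-2,3-dihydrobenzofuran-4-yl]ethan-1-one
Conditions: Dess–Martin periodinane, NaHCO3, CH2Cl2, rt
Reagents that add atoms: none
Why: Buffered Dess–Martin oxidation returns the ketone, removing the uncontrolled carbinol centre and the acid-ionisable benzylic C–O bond before the acid step.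

Step 16
Reactants: 25 cis ketone
Product: 27 2-[(2R,3R)-2-(3-bromo-4-hydroxyphenyl)-3-(3,5-dimethoxyphenyl)-6-methoxy-2,3-dihydrobenzofuran-4-yl]-1-(4-methoxyphenyl)ethan-1-one (2,3-trans), via cis-bromophenol 26 (not isolated)
Conditions: HCl, MeOH–THF, 45 °C, evaporation; CF3CO2H, CH2Cl2, 0 °C to rt
Reagents that add atoms: none
Why: Acidic methanolysis removes the methoxymethyl group (it would not survive the stronger acid anyway). Trifluoroacetic acid then ionises the C2–O bond, the cation being stabilised by the para-hydroxy group of ring B, and reclosure should give the thermodynamically favoured trans ring. C3 is not involved, so it stays R and C2 becomes R.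

Step 17
Reactants: 27 trans-bromophenol ketone
Product: 28 2-[(2R,3R)-2-[3-bromo-4-(methoxymethoxy)phenyl]-3-(3,5-dimethoxyphenyl)-6-methoxy-2,3-dihydrobenzofuran-4-yl]-1-(4-methoxyphenyl)ethan-1-one
Conditions: MOMCl, i-Pr2NEt, CH2Cl2, 0 °C to rt
Reagents that add atoms: chloromethyl methyl ether, COCCl
Why: The ring B phenol is protected again, because the α-arylation and the hydrogenation both need it masked; the ketone is inert to these conditions.

Step 18
Reactants: 28 trans ketone
Product: 29 1-(4-methoxyphenyl)-2-[(2R,3R)-2-[3-bromo-4-(methoxymethoxy)phenyl]-3-(3,5-dimethoxyphenyl)-6-methoxy-2,3-dihydrobenzofuran-4-yl]ethan-1-ol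
Conditions: NaBH4, MeOH–THF, 0 °C
Reagents that add atoms: none
Why: Borohydride reduction to the benzylic alcohol, the substrate for elimination; the carbinol configuration is irrelevant.

Step 19
Reactants: 29 alcohol
Product: 30 (2R,3R)-2-[3-bromo-4-(methoxymethoxy)phenyl]-3-(3,5-dimethoxyphenyl)-6-methoxy-4-[(E)-2-(4-methoxyphenyl)ethenyl]-2,3-dihydrobenzofuran
Conditions: Burgess reagent, toluene, 60 °C
Reagents that add atoms: none
Why: Burgess dehydration by syn-elimination of the sulfamate under neutral conditions; the only β-hydrogens are on the benzylic CH2, and conjugation should favour the E-stilbene. Acid is avoided because the stilbene beside C3 and the dihydrofuran would cyclise.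

Step 20
Reactants: 9 3-hydroxy-5-methoxy-2-(trimethylsilyl)phenyl trifluoromethanesulfonate; 31 4-methoxybenzyl alcohol
Product: 32 5-methoxy-3-[(4-methoxyphenyl)methoxy]-2-(trimethylsilyl)phenyl trifluoromethanesulfonate
Conditions: PPh3, DIAD, THF, 0 °C to rt
Reagents that add atoms: none
Why: Mitsunobu etherification as in step 8; the benzyl group now carries the 4-methoxyphenyl ring of C2″.

Step 21
Reactants: 32 eastern aryne precursor; 15 1-(3,5-dimethoxyphenyl)-3-(4-methoxyphenyl)propane-1,3-dione
Product: 34 2-[2-(3,5-dimethoxybenzoyl)-5-methoxy-3-[(4-methoxyphenyl)methoxy]phenyl]-1-(4-methoxyphenyl)ethan-1-one, via aryne 33 (not isolated)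
Conditions: CsF, MeCN, 80 °C
Reagents that add atoms: none
Why: Aryne acyl-alkylation as in step 9, with the same control of aryne regiochemistry by the alkoxy group and of acyl transfer by the electronic difference between the aroyl groups; it builds ring C with its three contiguous substituents.

Step 22
Reactants: 34 eastern diketone
Product: 35 (3,5-dimethoxyphenyl){2-[2-hydroxy-2-(4-methoxyphenyl)ethyl]-4-methoxy-6-[(4-methoxyphenyl)methoxy]phenyl}methanone (racemic carbinol)
Conditions: NaBH4, MeOH–THF, −20 to 0 °C
Reagents that add atoms: none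
Why: Chemoselective reduction of the unhindered aryl benzyl ketone, as in step 10.

Step 23
Reactants: 35 hydroxy ketone
Product: 36 tert-butyldimethylsilyl ether of 35
Conditions: TBSCl, imidazole, DMF, rt
Reagents that add atoms: tert-butyldimethylsilyl chloride, CC(C)(C)[Si](C)(C)Cl
Why: Protection of the alcohol against O–H insertion, as in step 11.

Step 24
Reactants: 36 silyl ether ketone
Product: 37 hydrazone of 36 (C=N–NH2 at the diaryl ketone carbon)
Conditions: N2H4·H2O, AcOH (cat.), n-BuOH, 110 °C
Reagents that add atoms: hydrazine, NN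
Why: Hydrazone formation at the hindered diaryl ketone, as in step 12.

Step 25
Reactants: 37 hydrazone
Product: 39 (2S,3R)-4-[2-(tert-butyldimethylsilyloxy)-2-(4-methoxyphenyl)ethyl]-3-(3,5-dimethoxyphenyl)-6-methoxy-2-(4-methoxyphenyl)-2,3-dihydrobenzofuran (2,3-cis), via diazo compound 38 (not isolated)
Conditions: MnO2, CH2Cl2, 0 °C, filtration; Rh2(PTAD)4 (1 mol %, enantiomer giving 3R), CH2Cl2, −20 °C to rt
Reagents that add atoms: none
Why: Oxidation to the diazo compound and enantioselective 1,5 carbene C–H insertion into the 4-methoxybenzyl ether, as in step 13; the cis ring with (3R) is expected.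

Step 26
Reactants: 39 cis-dihydrobenzofuran silyl ether
Product: 40 2-[(2S,3R)-3-(3,5-dimethoxyphenyl)-6-methoxy-2-(4-methoxyphenyl)-2,3-dihydrobenzofuran-4-yl]-1-(4-methoxyphenyl)ethan-1-ol
Conditions: TBAF, THF, rt
Reagents that add atoms: none
Why: Fluoride-mediated desilylation.

Step 27
Reactants: 40 alcohol
Product: 41 2-[(2S,3R)-3-(3,5-dimethoxyphenyl)-6-methoxy-2-(4-methoxyphenyl)-2,3-dihydrobenzofuran-4-yl]-1-(4-methoxyphenyl)ethan-1-one
Conditions: Dess–Martin periodinane, NaHCO3, CH2Cl2, rt
Reagents that add atoms: none
Why: Oxidation restores the aryl benzyl ketone needed for the union and removes the ionisable carbinol before the acid step.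

Step 28
Reactants: 41 cis ketone
Product: 42 2-[(2R,3R)-3-(3,5-dimethoxyphenyl)-6-methoxy-2-(4-methoxyphenyl)-2,3-dihydrobenzofuran-4-yl]-1-(4-methoxyphenyl)ethan-1-one (2,3-trans)
Conditions: CF3CO2H, CH2Cl2, 0 °C to rt
Reagents that add atoms: none
Why: Acid-mediated epimerisation at C2″ by reversible ionisation of the C2″–O bond (4-methoxybenzylic cation) and reclosure to the more stable trans ring; C3″ keeps its R configuration.

Step 29
Reactants: 30 western bromide; 42 eastern ketone
Product: 43 1-(4-methoxyphenyl)ethan-1-one whose C2 carries C4 of the eastern (2R,3R)-dihydrobenzofuran of 42 and the ring B carbon of 30 that held bromine (both epimers at C2 of the ethanone)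
Conditions: Pd2(dba)3, XPhos, NaOt-Bu, toluene, 80 °C
Reagents that add atoms: none
Why: Palladium-catalysed ketone α-arylation: zerovalent palladium inserts into the C–Br bond of ring B, the sodium enolate of 42 (the only enolisable site) transmetalates, and reductive elimination forms the C3′–ring B bond. The product stays as its more acidic enolate, so it is not arylated twice, and its α-centre is left as a base-labile mixture.

Step 30
Reactants: 43 triarylethanone
Product: 44 secondary alcohol from 43 with C3′ as R (carbinol configuration fixed by the catalyst and not needed)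
Conditions: RuCl2(xylbinap)(daipen) (2 mol %; matched ligand pair, enantiomer giving C3′ as R), KOt-Bu, H2 (20 atm), i-PrOH–toluene, 30 °C
Reagents that add atoms: none
Why: Noyori-type asymmetric ketone hydrogenation with dynamic kinetic resolution: alkoxide epimerises the doubly benzylic α-centre quickly and the chiral catalyst should reduce one α-epimer faster, which fixes C3′ as R. This catalyst class reduces C=O and leaves the stilbene alone.

Step 31
Reactants: 44 alcohol
Product: 46 nona-O-methyl ether of the target (all three dihydrobenzofurans (2R,3R) and trans), via phenol 45 (not isolated)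
Conditions: HCl (2 M), MeOH–THF, rt
Reagents that add atoms: none
Why: Mild acid removes the methoxymethyl ether and ionises the 4-methoxybenzylic alcohol; the ring B phenol captures the cation in a five-membered closure anti to ring C on C3′, which sets C2′ as R whatever the carbinol configuration was. The acid is kept weak so that the stilbene and the other two rings are not ionised.

Step 32
Reactants: 46 nona-O-methyl ether
Product: 47 CNP0184803.1 (target)
Conditions: BBr3, CH2Cl2, −78 to 0 °C; MeOH
Reagents that add atoms: none
Why: Lewis-acid cleavage of the nine aryl methyl ethers (boron binds oxygen, bromide attacks methyl); low temperature limits ionisation of the benzylic C–O bonds, and the trans rings are the thermodynamic isomers in any case.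

Compound list

1 | 5-methoxyresorcinol | COc1cc(O)cc(O)c1 | starting material
2 | 1-methoxy-3,5-bis(methoxymethoxy)benzene | COCOc1cc(OC)cc(OCOC)c1 | intermediate
3 | [4-methoxy-2,6-bis(methoxymethoxy)phenyl]lithium | [Li]c1c(OCOC)cc(OC)cc1OCOC | intermediate
4 | 2-bromo-5-methoxy-1,3-bis(methoxymethoxy)benzene | COCOc1cc(OC)cc(OCOC)c1Br | intermediate
5 | 2-bromo-5-methoxybenzene-1,3-diol | COc1cc(O)c(Br)c(O)c1 | intermediate
6 | 2-bromo-5-methoxy-1,3-bis(trimethylsilyloxy)benzene | COc1cc(O[Si](C)(C)C)c(Br)c(O[Si](C)(C)C)c1 | intermediate
7 | lithium 5-methoxy-2-(trimethylsilyl)-3-(trimethylsilyloxy)phenolate | [Li+].[O-]c1cc(OC)cc(O[Si](C)(C)C)c1[Si](C)(C)C | intermediate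
8 | 5-methoxy-2-(trimethylsilyl)-3-(trimethylsilyloxy)phenyl trifluoromethanesulfonate | COc1cc(O[Si](C)(C)C)c([Si](C)(C)C)c(OS(=O)(=O)C(F)(F)F)c1 | intermediate
9 | 3-hydroxy-5-methoxy-2-(trimethylsilyl)phenyl trifluoromethanesulfonate | COc1cc(O)c([Si](C)(C)C)c(OS(=O)(=O)C(F)(F)F)c1 | intermediate
10 | 3-bromo-4-hydroxybenzaldehyde | O=Cc1ccc(O)c(Br)c1 | starting material
11 | 3-bromo-4-(methoxymethoxy)benzaldehyde | COCOc1ccc(C=O)cc1Br | intermediate
12 | [3-bromo-4-(methoxymethoxy)phenyl]methanol | COCOc1ccc(CO)cc1Br | intermediate
13 | 4′-methoxyacetophenone | CC(=O)c1ccc(OC)cc1 | starting material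
14 | methyl 3,5-dimethoxybenzoate | COC(=O)c1cc(OC)cc(OC)c1 | starting material
15 | 1-(3,5-dimethoxyphenyl)-3-(4-methoxyphenyl)propane-1,3-dione | COc1ccc(C(=O)CC(=O)c2cc(OC)cc(OC)c2)cc1 | intermediate
16 | 3-{[3-bromo-4-(methoxymethoxy)phenyl]methoxy}-5-methoxy-2-(trimethylsilyl)phenyl trifluoromethanesulfonate | COCOc1ccc(COc2cc(OC)cc(OS(=O)(=O)C(F)(F)F)c2[Si](C)(C)C)cc1Br | intermediate
17 | 3-{[3-bromo-4-(methoxymethoxy)phenyl]methoxy}-5-methoxybenzyne | COC1=CC#CC(OCc2ccc(OCOC)c(Br)c2)=C1 | intermediate
18 | 2-[3-{[3-bromo-4-(methoxymethoxy)phenyl]methoxy}-2-(3,5-dimethoxybenzoyl)-5-methoxyphenyl]-1-(4-methoxyphenyl)ethan-1-one | COc1ccc(C(=O)Cc2cc(OC)cc(OCc3ccc(OCOC)c(Br)c3)c2C(=O)c2cc(OC)cc(OC)c2)cc1 | intermediate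
19 | western hydroxy ketone (racemic carbinol) | COc1ccc(C(O)Cc2cc(OC)cc(OCc3ccc(OCOC)c(Br)c3)c2C(=O)c2cc(OC)cc(OC)c2)cc1 | intermediate
20 | tert-butyldimethylsilyl ether of 19 | COc1ccc(C(O[Si](C)(C)C(C)(C)C)Cc2cc(OC)cc(OCc3ccc(OCOC)c(Br)c3)c2C(=O)c2cc(OC)cc(OC)c2)cc1 | intermediate
21 | hydrazone of 20 | COc1ccc(C(O[Si](C)(C)C(C)(C)C)Cc2cc(OC)cc(OCc3ccc(OCOC)c(Br)c3)c2C(=NN)c2cc(OC)cc(OC)c2)cc1 | intermediate
22 | western diaryldiazomethane | COc1ccc(C(O[Si](C)(C)C(C)(C)C)Cc2cc(OC)cc(OCc3ccc(OCOC)c(Br)c3)c2C(=[N+]=[N-])c2cc(OC)cc(OC)c2)cc1 | intermediate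
23 | (2S,3R)-cis-dihydrobenzofuran 1 with silyloxy side chain | COc1ccc(C(O[Si](C)(C)C(C)(C)C)Cc2cc(OC)cc3c2[C@@H](c2cc(OC)cc(OC)c2)[C@@H](c2ccc(OCOC)c(Br)c2)O3)cc1 | intermediate
24 | (2S,3R)-cis-dihydrobenzofuran 1 with hydroxy side chain | COc1ccc(C(O)Cc2cc(OC)cc3c2[C@@H](c2cc(OC)cc(OC)c2)[C@@H](c2ccc(OCOC)c(Br)c2)O3)cc1 | intermediate
25 | (2S,3R)-cis-dihydrobenzofuran 1 ketone | COc1ccc(C(=O)Cc2cc(OC)cc3c2[C@@H](c2cc(OC)cc(OC)c2)[C@@H](c2ccc(OCOC)c(Br)c2)O3)cc1 | intermediate
26 | (2S,3R)-cis-bromophenol ketone | COc1ccc(C(=O)Cc2cc(OC)cc3c2[C@@H](c2cc(OC)cc(OC)c2)[C@@H](c2ccc(O)c(Br)c2)O3)cc1 | intermediate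
27 | (2R,3R)-trans-bromophenol ketone | COc1ccc(C(=O)Cc2cc(OC)cc3c2[C@@H](c2cc(OC)cc(OC)c2)[C@H](c2ccc(O)c(Br)c2)O3)cc1 | intermediate
28 | (2R,3R)-trans ketone with methoxymethyl ether | COc1ccc(C(=O)Cc2cc(OC)cc3c2[C@@H](c2cc(OC)cc(OC)c2)[C@H](c2ccc(OCOC)c(Br)c2)O3)cc1 | intermediate
29 | (2R,3R)-trans alcohol | COc1ccc(C(O)Cc2cc(OC)cc3c2[C@@H](c2cc(OC)cc(OC)c2)[C@H](c2ccc(OCOC)c(Br)c2)O3)cc1 | intermediate
30 | western half: (2R,3R)-trans-dihydrobenzofuran 1 with E-stilbene and ring B bromide | COc1ccc(/C=C/c2cc(OC)cc3c2[C@@H](c2cc(OC)cc(OC)c2)[C@H](c2ccc(OCOC)c(Br)c2)O3)cc1 | intermediate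
31 | 4-methoxybenzyl alcohol | COc1ccc(CO)cc1 | starting material
32 | 5-methoxy-3-[(4-methoxyphenyl)methoxy]-2-(trimethylsilyl)phenyl trifluoromethanesulfonate | COc1ccc(COc2cc(OC)cc(OS(=O)(=O)C(F)(F)F)c2[Si](C)(C)C)cc1 | intermediate
33 | 5-methoxy-3-[(4-methoxyphenyl)methoxy]benzyne | COC1=CC#CC(OCc2ccc(OC)cc2)=C1 | intermediate
34 | 2-[2-(3,5-dimethoxybenzoyl)-5-methoxy-3-[(4-methoxyphenyl)methoxy]phenyl]-1-(4-methoxyphenyl)ethan-1-one | COc1ccc(COc2cc(OC)cc(CC(=O)c3ccc(OC)cc3)c2C(=O)c2cc(OC)cc(OC)c2)cc1 | intermediate
35 | eastern hydroxy ketone (racemic carbinol) | COc1ccc(COc2cc(OC)cc(CC(O)c3ccc(OC)cc3)c2C(=O)c2cc(OC)cc(OC)c2)cc1 | intermediate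
36 | tert-butyldimethylsilyl ether of 35 | COc1ccc(COc2cc(OC)cc(CC(O[Si](C)(C)C(C)(C)C)c3ccc(OC)cc3)c2C(=O)c2cc(OC)cc(OC)c2)cc1 | intermediate
37 | hydrazone of 36 | COc1ccc(COc2cc(OC)cc(CC(O[Si](C)(C)C(C)(C)C)c3ccc(OC)cc3)c2C(=NN)c2cc(OC)cc(OC)c2)cc1 | intermediate
38 | eastern diaryldiazomethane | COc1ccc(COc2cc(OC)cc(CC(O[Si](C)(C)C(C)(C)C)c3ccc(OC)cc3)c2C(=[N+]=[N-])c2cc(OC)cc(OC)c2)cc1 | intermediate
39 | (2S,3R)-cis-dihydrobenzofuran 3 with silyloxy side chain | COc1ccc(C(O[Si](C)(C)C(C)(C)C)Cc2cc(OC)cc3c2[C@@H](c2cc(OC)cc(OC)c2)[C@@H](c2ccc(OC)cc2)O3)cc1 | intermediate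
40 | (2S,3R)-cis-dihydrobenzofuran 3 with hydroxy side chain | COc1ccc(C(O)Cc2cc(OC)cc3c2[C@@H](c2cc(OC)cc(OC)c2)[C@@H](c2ccc(OC)cc2)O3)cc1 | intermediate
41 | (2S,3R)-cis-dihydrobenzofuran 3 ketone | COc1ccc(C(=O)Cc2cc(OC)cc3c2[C@@H](c2cc(OC)cc(OC)c2)[C@@H](c2ccc(OC)cc2)O3)cc1 | intermediate
42 | eastern half: (2R,3R)-trans-dihydrobenzofuran 3 ketone | COc1ccc(C(=O)Cc2cc(OC)cc3c2[C@@H](c2cc(OC)cc(OC)c2)[C@H](c2ccc(OC)cc2)O3)cc1 | intermediate
43 | triarylethanone (epimers at the α-carbon) | COc1ccc(/C=C/c2cc(OC)cc3c2[C@@H](c2cc(OC)cc(OC)c2)[C@H](c2ccc(OCOC)c(C(C(=O)c4ccc(OC)cc4)c4cc(OC)cc5c4[C@@H](c4cc(OC)cc(OC)c4)[C@H](c4ccc(OC)cc4)O5)c2)O3)cc1 | intermediate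
44 | alcohol with (R)-C3′ and methoxymethyl ether | COc1ccc(/C=C/c2cc(OC)cc3c2[C@@H](c2cc(OC)cc(OC)c2)[C@H](c2ccc(OCOC)c([C@H](C(O)c4ccc(OC)cc4)c4cc(OC)cc5c4[C@@H](c4cc(OC)cc(OC)c4)[C@H](c4ccc(OC)cc4)O5)c2)O3)cc1 | intermediate
45 | alcohol with (R)-C3′ and free ring B phenol | COc1ccc(/C=C/c2cc(OC)cc3c2[C@@H](c2cc(OC)cc(OC)c2)[C@H](c2ccc(O)c([C@H](C(O)c4ccc(OC)cc4)c4cc(OC)cc5c4[C@@H](c4cc(OC)cc(OC)c4)[C@H](c4ccc(OC)cc4)O5)c2)O3)cc1 | intermediate
46 | nona-O-methyl ether of the target | COc1ccc(/C=C/c2cc(OC)cc3c2[C@@H](c2cc(OC)cc(OC)c2)[C@H](c2ccc4c(c2)[C@@H](c2cc(OC)cc5c2[C@@H](c2cc(OC)cc(OC)c2)[C@H](c2ccc(OC)cc2)O5)[C@H](c2ccc(OC)cc2)O4)O3)cc1 | intermediate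
47 | CNP0184803.1 | Oc1ccc(/C=C/c2cc(O)cc3c2[C@@H](c2cc(O)cc(O)c2)[C@H](c2ccc4c(c2)[C@@H](c2cc(O)cc5c2[C@@H](c2cc(O)cc(O)c2)[C@H](c2ccc(O)cc2)O5)[C@H](c2ccc(O)cc2)O4)O3)cc1 | target

Total step count: 32. Longest linear sequence: 20 steps (steps 1–4, 8–19 and 29–32). The eastern branch (steps 1–4, 20–28, 29–32) has 17.

Steps least certain to work

Step 9 (key step; the same applies to step 21). The most likely failure is acyl transfer from the wrong carbonyl. The two aroyl groups differ only electronically, and opening of the alternative four-membered adduct would release the better-stabilised enolate, so the aryl anion may add to the 4-methoxybenzoyl group and give the isomer with the aryl groups exchanged. Protonation of the aryl anion before ring closure (plain α-arylation of the diketone) is the second risk. The fallback sets out from 16 and replaces the diketone by a β-ketoester, where the choice between ketone and ester is not in doubt. Methyl 3-(3,5-dimethoxyphenyl)-3-oxopropanoate F1 is made from 14 and methyl acetate with LiHMDS. With 16 and CsF in MeCN at 80 °C it should give methyl 2-[3-{[3-bromo-4-(methoxymethoxy)phenyl]methoxy}-2-(3,5-dimethoxybenzoyl)-5-methoxyphenyl]acetate F2. This is converted with N,O-dimethylhydroxylamine hydrochloride and i-PrMgCl into the N-methoxy-N-methylamide F3, and 4-methoxyphenylmagnesium bromide at −40 °C gives the aryl benzyl ketone; the hindered diaryl ketone should stay untouched. The fallback comes back to the route at 18.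

Step 13 (and step 25). The carbene may be diverted into the side chain: insertion into the silyloxy-bearing methine C–H, which is electronically activated and also 1,5 to the carbene, would give an indane. Hydrazone formation at the doubly ortho-substituted ketone (step 12) may also stall, and facial selectivity may be lower than for simpler benzyl ethers. The fallback sets out from 19 and changes both the mask of the side chain and the way the diazo compound is made. The alcohol is acylated with pivaloyl chloride to the pivalate F4, whose acyloxy group deactivates the neighbouring C–H bond toward electrophilic carbenes. Condensation with tosylhydrazide, which does not cleave the ester, gives the N-tosylhydrazone F5. Its sodium salt (NaH, benzyltriethylammonium chloride, dioxane, 60–80 °C) releases the diazo compound in situ (Bamford–Stevens) in the presence of Rh2(PTAD)4 (the enantiomer that leads to the 3R series) to give the cis-dihydrobenzofuran pivalate F6. Reduction with i-Bu2AlH removes the pivalate and returns to the route at 24.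

Step 30. The dynamic kinetic resolution may discriminate poorly between the two α-epimers of 43, since both α-substituents are ortho-substituted aryl rings, or the hindered ketone may be reduced too slowly for equilibration to keep pace; either gives a mixture at C3′. The fallback sets out from 43 and gives up catalyst control. NaBH4 reduces the ketone to the alcohol F7 as a mixture at both new centres. The acid of step 31 then closes each C3′ epimer to its own trans ring, giving 46 together with its C2′,C3′-bis-epimer F8. These are diastereomers and are separated by chromatography. The fallback returns to the route at 46 with half the material at best.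

Step 32. BBr3 or the HBr it generates may ionise the C2–O bond of dihydrobenzofuran 1 or protonate the stilbene, and the cation may close onto the resorcinol ring at C3 to form a seven-membered ring. Incomplete demethylation of the nine ethers is the other risk. The fallback sets out from 46 and uses a proton-buffered reagent and a purifiable derivative. AlCl3 with N,N-dimethylaniline in toluene at 90 °C cleaves the methyl ethers while the amine takes up the acid. The crude polyphenol is acetylated in the same flask (Ac2O, pyridine) to the nonaacetate F9, which can be chromatographed free of partly demethylated material. K2CO3 in MeOH at 0 °C then removes the acetates and gives 47.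

Step 8 (and step 20). The phenoxide that forms transiently in the Mitsunobu reaction may attack the neighbouring silicon; the silyl group would then shift from carbon to oxygen and the aryl anion would expel triflate, so the aryne precursor would be lost. The ortho silyl group also slows O-alkylation. The fallback sets out from 5 and 12 and attaches the benzyl group before silicon is moved to carbon. 12 is converted with CBr4 and PPh3 into 2-bromo-4-(bromomethyl)-1-(methoxymethoxy)benzene F10. An excess of 5 is mono-alkylated with it (K2CO3, acetone) to 2-bromo-3-{[3-bromo-4-(methoxymethoxy)phenyl]methoxy}-5-methoxyphenol F11, which is silylated with hexamethyldisilazane to its trimethylsilyl ether F12. One equivalent of n-BuLi at −100 °C should exchange the bromine flanked by two oxygens in preference to the ring B bromine; retro-Brook migration and Tf2O then give the triflate, returning to the route at 16. For the eastern series the same sequence with 4-methoxybenzyl chloride has no second bromine to worry about.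

Further compounds

F1 | step 9 | methyl 3-(3,5-dimethoxyphenyl)-3-oxopropanoate | COC(=O)CC(=O)c1cc(OC)cc(OC)c1
F2 | step 9 | methyl 2-[3-{[3-bromo-4-(methoxymethoxy)phenyl]methoxy}-2-(3,5-dimethoxybenzoyl)-5-methoxyphenyl]acetate | COC(=O)Cc1cc(OC)cc(OCc2ccc(OCOC)c(Br)c2)c1C(=O)c1cc(OC)cc(OC)c1
F3 | step 9 | 2-[3-{[3-bromo-4-(methoxymethoxy)phenyl]methoxy}-2-(3,5-dimethoxybenzoyl)-5-methoxyphenyl]-N-methoxy-N-methylacetamide | CON(C)C(=O)Cc1cc(OC)cc(OCc2ccc(OCOC)c(Br)c2)c1C(=O)c1cc(OC)cc(OC)c1
F4 | step 13 | pivalate of 19 | COc1ccc(C(OC(=O)C(C)(C)C)Cc2cc(OC)cc(OCc3ccc(OCOC)c(Br)c3)c2C(=O)c2cc(OC)cc(OC)c2)cc1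
F5 | step 13 | N-tosylhydrazone of F4 | COc1ccc(C(OC(=O)C(C)(C)C)Cc2cc(OC)cc(OCc3ccc(OCOC)c(Br)c3)c2C(=NNS(=O)(=O)c2ccc(C)cc2)c2cc(OC)cc(OC)c2)cc1
F6 | step 13 | (2S,3R)-cis-dihydrobenzofuran 1 with pivaloyloxy side chain | COc1ccc(C(OC(=O)C(C)(C)C)Cc2cc(OC)cc3c2[C@@H](c2cc(OC)cc(OC)c2)[C@@H](c2ccc(OCOC)c(Br)c2)O3)cc1
F7 | step 30 | alcohol from 43 as a mixture at C2′ and C3′ | COc1ccc(/C=C/c2cc(OC)cc3c2[C@@H](c2cc(OC)cc(OC)c2)[C@H](c2ccc(OCOC)c(C(C(O)c4ccc(OC)cc4)c4cc(OC)cc5c4[C@@H](c4cc(OC)cc(OC)c4)[C@H](c4ccc(OC)cc4)O5)c2)O3)cc1
F8 | step 30 | C2′,C3′-bis-epimer of 46 | COc1ccc(/C=C/c2cc(OC)cc3c2[C@@H](c2cc(OC)cc(OC)c2)[C@H](c2ccc4c(c2)[C@H](c2cc(OC)cc5c2[C@@H](c2cc(OC)cc(OC)c2)[C@H](c2ccc(OC)cc2)O5)[C@@H](c2ccc(OC)cc2)O4)O3)cc1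
F9 | step 32 | nonaacetate of the target | CC(=O)Oc1ccc(/C=C/c2cc(OC(C)=O)cc3c2[C@@H](c2cc(OC(C)=O)cc(OC(C)=O)c2)[C@H](c2ccc4c(c2)[C@@H](c2cc(OC(C)=O)cc5c2[C@@H](c2cc(OC(C)=O)cc(OC(C)=O)c2)[C@H](c2ccc(OC(C)=O)cc2)O5)[C@H](c2ccc(OC(C)=O)cc2)O4)O3)cc1
F10 | step 8 | 2-bromo-4-(bromomethyl)-1-(methoxymethoxy)benzene | COCOc1ccc(CBr)cc1Br
F11 | step 8 | 2-bromo-3-{[3-bromo-4-(methoxymethoxy)phenyl]methoxy}-5-methoxyphenol | COCOc1ccc(COc2cc(OC)cc(O)c2Br)cc1Br
F12 | step 8 | trimethylsilyl ether of F11 | COCOc1ccc(COc2cc(OC)cc(O[Si](C)(C)C)c2Br)cc1Br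
A1 | alternative 1 | nona-O-methyl ether of the target (identical with 46) | COc1ccc(/C=C/c2cc(OC)cc3c2[C@@H](c2cc(OC)cc(OC)c2)[C@H](c2ccc4c(c2)[C@@H](c2cc(OC)cc5c2[C@@H](c2cc(OC)cc(OC)c2)[C@H](c2ccc(OC)cc2)O5)[C@H](c2ccc(OC)cc2)O4)O3)cc1
A2 | alternative 1 | 2-(4-methoxyphenyl)-3,4-dihydro-2H-1,3-benzoxazine on ring B carrying both outer dihydrobenzofurans (configuration at the two benzoxazine carbons open) | COc1ccc(/C=C/c2cc(OC)cc3c2[C@@H](c2cc(OC)cc(OC)c2)[C@H](c2ccc4c(c2)C(c2cc(OC)cc5c2[C@@H](c2cc(OC)cc(OC)c2)[C@H](c2ccc(OC)cc2)O5)NC(c2ccc(OC)cc2)O4)O3)cc1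
A3 | alternative 2 | (2R,3R)-trans-dihydrobenzofuran 3 with ring C built (4-silyloxymethyl and 6-ethoxy) | CC(C)(C)[Si](C)(C)OCc1cc(OCC)cc2c1[C@@H](c1cc(OC)cc(OC)c1)[C@H](c1ccc(OC)cc1)O2
A4 | alternative 2 | 1,6-diyne with ynol ether and internal alkyne | C#CO[C@@H](c1ccc(OC)cc1)[C@H](c1cc(OC)cc(OC)c1)C#CCO[Si](C)(C)C(C)(C)C
A5 | alternative 2 | ethoxyacetylene | CCOC#C
A6 | alternative 3 | secondary benzylic boronate holding C2′ and C3′ | COc1ccc(/C=C/c2cc(OC)cc3c2[C@@H](c2cc(OC)cc(OC)c2)[C@H](c2ccc(Cl)c(c2)[C@@H](c2cc(OC)cc4c2[C@@H](c2cc(OC)cc(OC)c2)[C@H](c2ccc(OC)cc2)O4)[C@H](c2ccc(OC)cc2)B2OC(C)(C)C(C)(C)O2)O3)cc1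
A7 | alternative 3 | eastern (E)-alkenyl pinacol boronate | CC1(C)OB(/C=C/c2cc(OC)cc3c2[C@@H](c2cc(OC)cc(OC)c2)[C@H](c2ccc(OC)cc2)O3)OC1(C)C
A8 | alternative 3 | 4-methoxyphenyllithium | [Li]c1ccc(OC)cc1
A9 | alternative 3 | western aryl triflate with ortho chlorine | COc1ccc(/C=C/c2cc(OC)cc3c2[C@@H](c2cc(OC)cc(OC)c2)[C@H](c2ccc(Cl)c(OS(=O)(=O)C(F)(F)F)c2)O3)cc1
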